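**One run.** I had one run to go on.

- autumn: substrate 0.035 M; run made earlier
- flask: substrate 0.069 M; time 3.0 d

autumn run (percent of the substrate charged): time / h: target / % = 1.33: 21; 4.00: 31; 6.00: 34; 10.0: 21; 15.0: 8

(readings scatter by 2 percentage points)

* the moment within 3.0 d at which there is most target
* the amount of target, in percent of the substrate charged, at that time

- a reading or a percentage of target counts all its forms, free or not

**Zero point.** With first-order steps the percent curve is the same at any charge, so I took the autumn peak reading, 34% at 6.00 h, as my zero. But the autumn target then fell nearly straight, and a first-order loss curves.

**Fixed drain.** From the autumn readings I took the fixed drain (a zero-order loss), the concentration of target lost per hour between the peak reading and the last reading: 1.01 mM h⁻¹. Up to the peak time that cost the autumn run 17.3%, so about 51.3% had been made. The same drain on the flask's larger charge cost 8.79%, about half as much, which left 42.5%.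

**Weak link.** The last reading may already lie on a bend. From the peak reading and the next one, the drain became 1.14 mM h⁻¹ and the flask 43.6%. I committed to that, somewhat after 6.00 h.

**Result.** The forecast, unlike my reckoning, gave 35% at 0.37 d, reading the fall as “a saturated catalyst or site working at a fixed absolute rate”. The flask gave 48.5% at 0.333 d.

    substrate ⇌ target (K = 3.70, k = 0.230 h⁻¹)
    target → over-reaction product (k = 0.250 h⁻¹)
    substrate + target → side product (k = 3.20 M⁻¹ h⁻¹)
    crystals ⇌ target, rate k4*(cs4 - [target]) while solid is left; crystals form when [target] > cs4 (solubility = 7.10 mM, k = 18.0 h⁻¹)

**Why higher.** The turning of target into over-reaction product held the flask's peak down, though it was not the whole story: without that step the highest amount was 77.4%, against 48.5%. The saturation of target raised the peak in part: without it the highest amount was 24.7%, against 48.5%. At the best time, crystals made up 38.2% of the flask's 48.5% target. Between 0.416 d and 1.33 d the flask lost 1.39 mM h⁻¹, faster than my drain.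

**Neighbour.** On the neighbour flask's 0.017 M, the drain cost 35.7% by 6.00 h, which left 15.6%. The computed best there was 30.1%, or 5.12 mM of target, less than the 7.1 mM at which crystals form, so the drain reckoning does not carry over to that flask.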